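The trap in these runs was to read the starting material against the clock, since Monday's and Tuesday's flasks held different amounts of enzyme, so I read it against the enzyme dose, free enzyme charged times time.

| flask | starting material | second substrate | free enzyme | remark | time |
|---|---|---|---|---|---|
| Monday's | 0.010 M | 0.040 M (fed, over 20 min) | 0.49 µM | run made earlier; the fed solution adds 0.20 times the starting volume |  |
| Tuesday's | 0.010 M | 0.040 M (fed, over 20 min) | 0.73 µM | run made earlier; the fed solution adds 0.20 times the starting volume |  |
| flask | 0.010 M | 0.0400 M (fed, over 20 min) | 0.98 µM | the fed solution adds 0.20 times the starting volume | 30 min |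

| run | time / min | target / % | starting material / % |
|---|---|---|---|
| Monday's | 1.33 | 0.7 | 99.0 |
| Monday's | 3.00 | 5.0 | 95.8 |
| Monday's | 8.00 | 20.7 | 79.7 |
| Monday's | 20.0 | 57.4 | 42.5 |
| Tuesday's | 5.00 | 14.0 | 84.6 |
| Tuesday's | 10.0 | 38.7 | 61.9 |
| Tuesday's | 15.0 | 59.9 | 40.2 |
| Tuesday's | 20.0 | 75.8 | 24.1 |

(standard deviation of a reading: 0.3 percentage points)

- every charge counts on the volume at the start, and the solution that is fed holds the whole dose
- steps thought possible: 2 second substrate -> homo dimer; second substrate + loaded enzyme <-> second complex; starting material + free enzyme <-> first complex; first complex -> loaded enzyme + first product; second complex -> free enzyme + target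

* the target in the flask at 30 min, as a percentage of the starting material charged
* the starting material in the flask at 30 min, as a percentage of the starting material charged
* concentration of first product at 30 min, in M

I replaced each curve by its mean: the logarithm of the charge over the fraction left, divided by the dose, which I called the mean decay per dose. Monday's flask at 20.0 min had a dose of 0.588 mM·s and a mean of 1460 M⁻¹ s⁻¹. Tuesday's flask at 20.0 min had 0.876 mM·s and a mean of 1620 M⁻¹ s⁻¹. But the mean was larger at the larger dose, so one constant would err, and I carried a straight line through the two means.

The flask's dose of 1.76 mM·s is twice Tuesday's, more than in either run, and the line gives 2150 M⁻¹ s⁻¹. So I expected 2.27% of the starting material left, the target as the rest, 97.7%, since the two summed to 99.9% at Monday's end, and first product at 0.00814 M in the diluted volume.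

The forecast said 94%, 6% and 0.00783 M, holding that “the homo dimer drain holds it at a steady level”.

The flask gave 97.9%, 2.09% and 0.00816 M.

    2 second substrate → homo dimer (k = 0.0280 M⁻¹ s⁻¹)
    second substrate + loaded enzyme ⇌ second complex (K = 15.0 M⁻¹, k = 4900 M⁻¹ s⁻¹)
    starting material + free enzyme ⇌ first complex (K = 98.0 M⁻¹, k = 16000 M⁻¹ s⁻¹)
    first complex → loaded enzyme + first product (k = 54.0 s⁻¹)
    second complex → free enzyme + target (k = 430 s⁻¹)

The flask's own mean came to 2198 M⁻¹ s⁻¹. At 10.0 min in the flask, the half-life of starting material by the forward rate alone of its step with free enzyme to first complex, the way back not counted, was 1.6 min, short against the 30 min of the flask. For the neighbour flask with 2.4 × 10⁻⁷ M of free enzyme, whose dose lay below both runs, the line gives 1360 M⁻¹ s⁻¹, hence 55.5% left, and that flask held 53.1% of its starting material.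

The earlier runs and the new flask are calculated for an exercise, noise included.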